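**Remark on the chemistry:** 12 has no stereocenter, and its two proton tautomers are the same compound. Henicosanoic acid (1), 2,5-dimethoxytoluene (3) and methanol (7) are taken as purchasable.

## The problem

Compound 12 is a fully substituted 1,4-benzoquinone with no ring fusion and no stereocenter, so the difficulty is purely regiochemical. With the ring numbered C1 (carbonyl), C2 (hydroxyl), C3 (henicosyl), C4 (carbonyl), C5 (hydroxyl) and C6 (methyl), the two alkyl groups are para to each other and so are the two hydroxyls. One C–C bond must join an unbranched C21 chain to the ring para to the methyl group, and two C–O bonds must be made at C2 and C5. The 2,5-dihydroxyquinone is a vinylogous acid, redox-active and chelating, and is poorly suited to chromatography or to being carried through several steps. The alkylquinones on the way are sensitive to base, and the electron-rich hydroquinones to air. The C21 chain makes every intermediate waxy and sparingly soluble in polar media, so the chain should go on early by robust chemistry and the free hydroxyls should appear last. The feature that invites the key step is that C2 and C5 are exactly the two unsubstituted ring carbons of hydroquinone 6; in the derived quinone 8 each of them is β to a carbonyl, so oxidation followed by conjugate addition of an oxygen nucleophile has no regiochemical choice to make.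

## Retrosynthesis

**12 ⇒ 11.** The two hydroxyls at C2 and C5 are traced back to methoxyls. Making the free dihydroxyquinone directly in the oxidative step would expose an acidic, chelating product to the electrolysis and would require water to add to a lipophilic quinone. Dimethyl ether 11 is neutral and can be crystallised or chromatographed. The forward reaction is a twofold addition–elimination of hydroxide on two vinylogous esters, and it must go to completion at both positions.

**11 ⇒ 6 + 7.** Both ring C–O bonds (C2–O and C5–O) are cut and the oxidation level is lowered from quinone to hydroquinone. Neighbouring options, such as two rounds of acid-catalysed acetoxylation, oxidative amination with later hydrolysis, or halogenation and displacement, spend more steps or reagents on the same two bonds. Precursor 6 carries only two of the four oxygens and is a plain 1,2,4,5-tetrasubstituted benzene with two free positions. The forward reaction must remove six electrons and add two molecules of 7, one for each new C–O bond. It runs through quinone 8 and the monomethoxyquinones 9 or 10. The additions to an alkylated, then alkoxylated, quinone must proceed at a potential low enough to spare the benzylic C–H bonds.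

**6 ⇒ 5.** The two aryl O–CH3 bonds are the only change. The methyl ethers are carried because the preceding C–C bond formation is best run on an arene that cannot be oxidised and has clear directing effects. The forward step is exhaustive ether cleavage with BBr3 and isolation of 6 without air oxidation.

**5 ⇒ 4.** The benzylic CH2 is traced to a ketone. No skeletal bond is cut, but this prepares the aryl–chain disconnection as an acylation. Direct alkylation with a C21 electrophile would suffer rearrangement and polyalkylation. The forward step must deoxygenate an aryl ketone next to a methoxyl without touching the ethers.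

**4 ⇒ 2 + 3.** The bond between the ring and the first chain carbon is cut. In 3 the carbon para to the methyl group is ortho to a methoxyl and unhindered. The other two CH positions are either flanked on both sides or lack the para-methyl activation. Friedel–Crafts acylation should therefore place the chain para to methyl, exactly as 12 requires. Both partners are simple.

**2 ⇒ 1.** The C–Cl bond is traced to the commercial C21 acid 1.

## Roads not taken

Alternative 1: The benzene ring is cut at C1–C6 and unravelled through a dienylketene to a four-membered ring. On heating, cyclobutenone A2 (4-[(1Z)-1-ethoxyprop-1-enyl]-3-henicosyl-4-hydroxy-2-isopropoxycyclobut-2-en-1-one) should open by 4π-electrocyclic cleavage. The ketene carbon then closes onto the propenyl CH carbon by 6π-electrocyclisation, and tautomerisation gives the fully substituted hydroquinone A1 (2-ethoxy-6-henicosyl-5-isopropoxy-3-methylbenzene-1,4-diol).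
- Merits: all four oxygens and both alkyl groups are fixed by construction, and the thermal step is dependable for this class. Here it is better than the chosen plan, whose C–O bond formation depends on addition to a deactivated quinone.
- Weak points: building A2 requires a long-chain organolithium reagent at low temperature. It also requires a second, lithiated enol-ether nucleophile to attack the ring carbonyl next to the chain-bearing carbon, which is the less electrophilic, vinylogous-ester carbonyl. The normal mode of attack would leave chain and methyl meta, so a longer protect–add–transpose sequence is needed.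
- A1 must still be oxidised and freed of two different ethers, and the four-membered-ring starting material is costly.
- Comparison: the chosen plan offers the commodity arene 3, no organometallic steps, a comparable step count, and a classical halogen-displacement reserve for its uncertain step.

Alternative 2: The ring bond that becomes C3–C4 is cut, leading back to the open-chain triketo ester A4 (methyl 4-methyl-3,5,7-trioxooctacosanoate). Under mild base and then acid, the C2 methylene of A4 should add to its C7 ketone. Dehydration and enolisation then give the resorcylate A3 (methyl 6-henicosyl-2,4-dihydroxy-3-methylbenzoate).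
- Merits: it follows the likely polyketide origin, and the para relationship of chain and methyl is set by the order of the chain carbons.
- Weak points: A4 is a C28 polycarbonyl compound that needs polyanion acylations and can cyclise in other modes, for example to pyrones. The ester of A3 is not in the target and must be removed.
- The decisive weakness is that A3 carries only the oxygens at C1 and C5. The oxygens at C2 and C4 still have to be introduced by two ring oxidations, which is the same C–O problem reached by a longer road.
- Comparison: its only advantage is the biomimetic ring assembly, which the chosen plan does not need because the ring is bought. It is several steps longer.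

Alternative 3: Three ring bonds (C1–C6, C3–C4, C4–C5) are cut at once. Heating the pentacarbonylchromium carbene complex A6, (CO)5Cr=C(OMe)C(OMe)=CHC21H43, with alkyne A7 (1-ethoxyprop-1-yne) should give, with insertion of one CO ligand, the phenol A5 (2-ethoxy-6-henicosyl-4,5-dimethoxy-3-methylphenol).
- Merits: this is the most convergent route, and it delivers the ring with every substituent in one step. In convergence it beats the chosen plan.
- Weak points: it uses stoichiometric zerovalent chromium. A6 needs several steps, since a long-chain enol ether must be made, lithiated, and converted to the carbene.
- The regiochemistry of insertion of A7 is uncertain, because ethoxy and methyl differ little in size. The wrong orientation would put chain and methyl meta. Electron-rich alkynes of this kind can also divert to products without CO insertion.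
- A5 still needs oxidation and cleavage of two ethers.
- Comparison: the chosen plan has no regiochemical question in its key step, and it uses no heavy metal beyond a zinc salt.

Key step: step 5

## Route

Step 1
Reactants: 1 henicosanoic acid
Product: 2 henicosanoyl chloride
Conditions: (COCl)2, cat. DMF, CH2Cl2, 0 °C to rt; evaporate
Reagents that add atoms: oxalyl chloride, ClC(=O)C(=O)Cl
Why: Acid chloride formation under DMF (chloroiminium) catalysis; the by-products are gases, so the crude chloride can be used directly.

Step 2
Reactants: 2 henicosanoyl chloride; 3 2,5-dimethoxytoluene
Product: 4 1-(2,5-dimethoxy-4-methylphenyl)henicosan-1-one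
Conditions: AlCl3 (1.2 equiv), CH2Cl2, 0 °C; then ice/aq. HCl
Reagents that add atoms: none
Why: Friedel–Crafts acylation; the carbon para to methyl is activated by the ortho methoxyl and the para methyl and is the least hindered, and the deactivating acyl group prevents a second substitution.

Step 3
Reactants: 4 1-(2,5-dimethoxy-4-methylphenyl)henicosan-1-one
Product: 5 1-henicosyl-2,5-dimethoxy-4-methylbenzene
Conditions: Et3SiH (3 equiv), CF3CO2H, CH2Cl2, rt to 40 °C
Reagents that add atoms: none
Why: Ionic hydrogenation of an electron-rich aryl ketone; hydride transfer to the protonated ketone, ionisation of the benzylic alcohol and a second hydride transfer give the methylene, and the aryl ethers are inert.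

Step 4
Reactants: 5 1-henicosyl-2,5-dimethoxy-4-methylbenzene
Product: 6 2-henicosyl-5-methylbenzene-1,4-diol
Conditions: BBr3 (3 equiv), CH2Cl2, −78 °C to rt; H2O; aq. Na2S2O4 wash under N2
Reagents that add atoms: none
Why: Lewis-acid cleavage of aryl methyl ethers through the aryloxyborane and bromide attack on methyl; the reducing wash keeps the hydroquinone from air oxidation.

Step 5
Reactants: 6 2-henicosyl-5-methylbenzene-1,4-diol; 7 methanol
Product: 11 3-henicosyl-2,5-dimethoxy-6-methyl-1,4-benzoquinone, via 2-henicosyl-5-methyl-1,4-benzoquinone 8 (not isolated), via 2-henicosyl-3-methoxy-5-methyl-1,4-benzoquinone 9 (not isolated), via 5-henicosyl-3-methoxy-2-methyl-1,4-benzoquinone 10 (not isolated)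
Conditions: divided cell, graphite-felt anode, Pt cathode, LiClO4 (0.1 M), ZnCl2 (1 equiv), MeOH/CH2Cl2 3:1, 35 °C, N2, anode held at the first oxidation wave of 6 (about +0.7 V vs Ag/AgCl), about 6 F/mol
Reagents that add atoms: methanol, CO
Why: Proposed new method: the anode takes two electrons and two protons from 6 to give quinone 8; ZnCl2-activated 8 accepts one molecule of methanol (7) at one of its two ring CH carbons, each β to a carbonyl, and enolisation gives a methoxyhydroquinone that is more electron-rich than 6 and is oxidised at once to 9 or 10. A second molecule of methanol, drawn from the solvent, adds at the one remaining CH carbon and a third two-electron oxidation gives 11, so that two methanol units are incorporated and six electrons are removed in all, while protons are reduced to H2 at the cathode. The closest known reactions are the anodic methoxylation of catechols to 4,5-dimethoxy-1,2-benzoquinones in methanol and the ZnCl2-promoted conversion of 1,4-benzoquinone into 2,5-dimethoxy-1,4-benzoquinone in methanol, where further quinone serves as the oxidant; here the electrode takes that role, but the sequence has not been shown on a 2,5-dialkylhydroquinone. No ring is closed and no stereocenter is formed. Site selectivity needs no control, because C2 and C5 are the only ring CH positions and the mono-adducts 9 and 10 converge on 11. Chemoselectivity over oxidation of the benzylic CH2 and CH3 groups and of methanol depends on holding the anode at the hydroquinone wave, well below the potentials those processes need. The divided cell keeps the quinones and the zinc salt away from the cathode, and the electrolysis should end by itself once no ring C–H is left.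

Step 6
Reactants: 11 3-henicosyl-2,5-dimethoxy-6-methyl-1,4-benzoquinone
Product: 12 3-henicosyl-2,5-dihydroxy-6-methyl-1,4-benzoquinone
Conditions: 2 M aq. NaOH, THF, 50 °C, N2; then 2 M aq. HCl to pH 1
Reagents that add atoms: sodium hydroxide, [Na+].[OH-]
Why: Hydrolysis of two vinylogous methyl esters by conjugate addition of hydroxide and loss of methoxide; the dianion of the dihydroxyquinone is stable to base and gives 12 on acidification.

## Compound list

1 | henicosanoic acid | CCCCCCCCCCCCCCCCCCCCC(=O)O | starting material
2 | henicosanoyl chloride | CCCCCCCCCCCCCCCCCCCCC(=O)Cl | intermediate
3 | 2,5-dimethoxytoluene (1,4-dimethoxy-2-methylbenzene) | COc1ccc(OC)c(C)c1 | starting material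
4 | 1-(2,5-dimethoxy-4-methylphenyl)henicosan-1-one | CCCCCCCCCCCCCCCCCCCCC(=O)c1cc(OC)c(C)cc1OC | intermediate
5 | 1-henicosyl-2,5-dimethoxy-4-methylbenzene | CCCCCCCCCCCCCCCCCCCCCc1cc(OC)c(C)cc1OC | intermediate
6 | 2-henicosyl-5-methylbenzene-1,4-diol | CCCCCCCCCCCCCCCCCCCCCc1cc(O)c(C)cc1O | intermediate
7 | methanol | CO | starting material
8 | 2-henicosyl-5-methyl-1,4-benzoquinone | CCCCCCCCCCCCCCCCCCCCCC1=CC(=O)C(C)=CC1=O | intermediate
9 | 2-henicosyl-3-methoxy-5-methyl-1,4-benzoquinone | CCCCCCCCCCCCCCCCCCCCCC1=C(OC)C(=O)C(C)=CC1=O | intermediate
10 | 5-henicosyl-3-methoxy-2-methyl-1,4-benzoquinone | CCCCCCCCCCCCCCCCCCCCCC1=CC(=O)C(C)=C(OC)C1=O | intermediate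
11 | 3-henicosyl-2,5-dimethoxy-6-methyl-1,4-benzoquinone | CCCCCCCCCCCCCCCCCCCCCC1=C(OC)C(=O)C(C)=C(OC)C1=O | intermediate
12 | 3-henicosyl-2,5-dihydroxy-6-methyl-1,4-benzoquinone | CCCCCCCCCCCCCCCCCCCCCC1=C(O)C(=O)C(C)=C(O)C1=O | target

## Step count and risk

Total steps: 6. Longest linear sequence: 6 steps (1 → 2 → 4 → 5 → 6 → 11 → 12).

**Step 5 (key step, proposed new method).**
- Risk: the electrolysis may stall after the first two-electron oxidation, because methanol adds slowly to a quinone carrying two alkyl groups. It may also stall after the first methoxylation, because the methoxyl deactivates the ring further. Raising the potential to force conversion would start benzylic oxidation.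
- Fallback (known chemistry), from 6 back to 11: treat 6 with Br2 (3 equiv) in AcOH. This brominates both free ring positions and oxidises the ring, giving 2,5-dibromo-3-henicosyl-6-methyl-1,4-benzoquinone F1. NaOMe (2.2 equiv) in MeOH/THF at 0 °C then replaces both bromides by addition–elimination to give 11.

**Step 6.**
- Risk: hydrolysis may stop after one methoxyl, because the first hydroxyquinone anion makes the ring a poorer acceptor for the second hydroxide. Prolonged hot alkali may degrade the ring.
- Fallback, from 11 back to 12: reduce 11 with aq. Na2S2O4 to 3-henicosyl-2,5-dimethoxy-6-methylbenzene-1,4-diol F2. Cleave both ethers with BBr3 in CH2Cl2 to 3-henicosyl-6-methylbenzene-1,2,4,5-tetrol F3. Stir F3 in air, which oxidises it to 12.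

**Step 2.**
- Risk: AlCl3 may cleave the methoxyl ortho to the new ketone by chelation. The waxy acyl chloride complex may also acylate sluggishly at 0 °C, giving a mixture that is harder to purify.
- Fallback, from 1 back to 6: heat acid 1 with 2-methylbenzene-1,4-diol F4 in BF3·OEt2 at about 110 °C. This Fries-type acylation para to methyl gives 1-(2,5-dihydroxy-4-methylphenyl)henicosan-1-one F5. Clemmensen reduction (Zn(Hg), aq. HCl, EtOH/toluene, reflux) then gives 6, with no methyl ethers and no steps 1 to 4.

**Step 4.**
- Risk: cleavage of the second ether may be incomplete, and the electron-rich hydroquinone may partly oxidise in air during work-up.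
- Fallback, from 5 back to 6: oxidative demethylation with (NH4)2Ce(NO3)6 in MeCN/H2O gives quinone 8 directly. Reduction with aq. Na2S2O4 gives 6. Alternatively 8 can be fed to the electrolysis of step 5, where it is the first intermediate.

## Further compounds

F1 | step 5 | 2,5-dibromo-3-henicosyl-6-methyl-1,4-benzoquinone | CCCCCCCCCCCCCCCCCCCCCC1=C(Br)C(=O)C(C)=C(Br)C1=O
F2 | step 6 | 3-henicosyl-2,5-dimethoxy-6-methylbenzene-1,4-diol | CCCCCCCCCCCCCCCCCCCCCc1c(OC)c(O)c(C)c(OC)c1O
F3 | step 6 | 3-henicosyl-6-methylbenzene-1,2,4,5-tetrol | CCCCCCCCCCCCCCCCCCCCCc1c(O)c(O)c(C)c(O)c1O
F4 | step 2 | 2-methylbenzene-1,4-diol | Cc1cc(O)ccc1O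
F5 | step 2 | 1-(2,5-dihydroxy-4-methylphenyl)henicosan-1-one | CCCCCCCCCCCCCCCCCCCCC(=O)c1cc(O)c(C)cc1O
F0 | step 4 | none | none
A1 | alternative 1 | 2-ethoxy-6-henicosyl-5-isopropoxy-3-methylbenzene-1,4-diol | CCOc1c(C)c(O)c(OC(C)C)c(CCCCCCCCCCCCCCCCCCCCC)c1O
A2 | alternative 1 | 4-[(1Z)-1-ethoxyprop-1-enyl]-3-henicosyl-4-hydroxy-2-isopropoxycyclobut-2-en-1-one (racemic; alkene geometry of no consequence) | CCO/C(=C\C)C1(O)C(CCCCCCCCCCCCCCCCCCCCC)=C(OC(C)C)C1=O
A3 | alternative 2 | methyl 6-henicosyl-2,4-dihydroxy-3-methylbenzoate | COC(=O)c1c(O)c(C)c(O)cc1CCCCCCCCCCCCCCCCCCCCC
A4 | alternative 2 | methyl 4-methyl-3,5,7-trioxooctacosanoate (racemic, enolisable) | COC(=O)CC(=O)C(C)C(=O)CC(=O)CCCCCCCCCCCCCCCCCCCCC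
A5 | alternative 3 | 2-ethoxy-6-henicosyl-4,5-dimethoxy-3-methylphenol | COc1c(C)c(OCC)c(O)c(CCCCCCCCCCCCCCCCCCCCC)c1OC
A6 | alternative 3 | pentacarbonyl(1,2-dimethoxytetracos-2-en-1-ylidene)chromium, (CO)5Cr=C(OMe)C(OMe)=CHC21H43 (alkene geometry not fixed) | CCCCCCCCCCCCCCCCCCCCCC=C(OC)C(OC)=[Cr](=C=O)(=C=O)(=C=O)(=C=O)=C=O
A7 | alternative 3 | 1-ethoxyprop-1-yne | CCOC#CC
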